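Locants follow germacrane numbering. The ten-membered ring is cut at C6–C7: an oxygen on C6 next to the C4–C5 epoxide (an E-alkene before oxidation) and a three-carbon branch on C7 form the retron of a [2,3]-Wittig shift across a C6–O–C12 ether. Lithiation at C6 of a thirteen-membered (E,E,E)-diallylic ether carrying a silyloxy group on C8 should in one operation join C6 to C7, break O–C12, reveal the isopropenyl group and contract the macrocycle to the ten-membered carbocycle, the C8 centre steering the configuration of C7 and C6. Because that relay runs anti to the C8–O bond, C8 is made 8S and inverted late through its ketone.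

Key step: step 18

Remark: the carbanion is assumed to add to C7 anti to the C8–O bond with H8 in the alkene plane, so the ether is built as the 8S epimer; germacrane numbering means ring carbons C1–C10, methyl C14 on C10, methyl C15 on C4 and the C11–C13 chain on C7; 4-(allyloxy)benzoic acid is taken as a purchased compound.

Step 1
Reactants: 1 geraniol
Product: 2 geranyl 4-methoxybenzyl ether
Conditions: NaH, 4-methoxybenzyl chloride, Bu4NI (cat.), THF, 0 °C → rt
Reagents that add atoms: 4-methoxybenzyl chloride, COc1ccc(CCl)cc1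
Why: Williamson etherification of the sodium alkoxide by the benzylic chloride protects the future C6 oxygen without touching either alkene.

Step 2
Reactants: 2 geranyl 4-methoxybenzyl ether
Product: 3 (2E,6E)-8-[(4-methoxybenzyl)oxy]-2,6-dimethylocta-2,6-dien-1-ol
Conditions: SeO2 (cat.), t-BuOOH, salicylic acid (cat.), CH2Cl2, rt
Reagents that add atoms: tert-butyl hydroperoxide, CC(C)(C)OO
Why: SeO2-catalysed allylic oxidation (ene reaction then [2,3]-shift) hydroxylates the E-methyl group of the electron-rich terminal alkene (future C9), leaving the alkene next to the ether oxygen alone and keeping the E geometry.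

Step 3
Reactants: 3 (2E,6E)-8-[(4-methoxybenzyl)oxy]-2,6-dimethylocta-2,6-dien-1-ol
Product: 4 1-({[(2E,6E)-8-bromo-3,7-dimethylocta-2,6-dien-1-yl]oxy}methyl)-4-methoxybenzene
Conditions: CBr4, PPh3, CH2Cl2, 0 °C
Reagents that add atoms: carbon tetrabromide, BrC(Br)(Br)Br
Why: Appel bromination converts the primary allylic alcohol into the bromide by SN2 displacement without allylic transposition.

Step 4
Reactants: 4 1-({[(2E,6E)-8-bromo-3,7-dimethylocta-2,6-dien-1-yl]oxy}methyl)-4-methoxybenzene
Product: 5 1-({[(2E,6E)-3,7-dimethyl-8-(phenylsulfonyl)octa-2,6-dien-1-yl]oxy}methyl)-4-methoxybenzene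
Conditions: PhSO2Na, DMF, rt
Reagents that add atoms: sodium benzenesulfinate, [Na+].[O-]S(=O)c1ccccc1
Why: S-alkylation of the sulfinate by the allylic bromide (SN2) gives the allylic sulfone that serves as the C9 nucleophile.

Step 5
Reactants: 6 prenyl acetate
Product: 7 (2E)-4-hydroxy-3-methylbut-2-en-1-yl acetate
Conditions: SeO2 (cat.), t-BuOOH, CH2Cl2, rt
Reagents that add atoms: tert-butyl hydroperoxide, CC(C)(C)OO
Why: The same SeO2-catalysed allylic oxidation hydroxylates the E-methyl group (future C12), while the acetoxymethyl carbon is kept as the future C8.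

Step 6
Reactants: 7 (2E)-4-hydroxy-3-methylbut-2-en-1-yl acetate
Product: 8 (2E)-4-[(tert-butyldimethylsilyl)oxy]-3-methylbut-2-en-1-yl acetate
Conditions: TBSCl, imidazole, CH2Cl2, 0 °C → rt
Reagents that add atoms: tert-butyldimethylsilyl chloride, CC(C)(C)[Si](C)(C)Cl
Why: Imidazole-promoted silylation protects the primary C12 alcohol.

Step 7
Reactants: 8 (2E)-4-[(tert-butyldimethylsilyl)oxy]-3-methylbut-2-en-1-yl acetate
Product: 9 (2E)-4-[(tert-butyldimethylsilyl)oxy]-3-methylbut-2-en-1-ol
Conditions: K2CO3 (cat.), MeOH, 0 °C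
Reagents that add atoms: none
Why: Base-catalysed transesterification with methanol removes the acetate while the silyl ether survives.

Step 8
Reactants: 9 (2E)-4-[(tert-butyldimethylsilyl)oxy]-3-methylbut-2-en-1-ol
Product: 10 (2E)-4-[(tert-butyldimethylsilyl)oxy]-3-methylbut-2-enal
Conditions: MnO2, CH2Cl2, rt
Reagents that add atoms: none
Why: MnO2 oxidises the allylic alcohol selectively to the E-enal, whose aldehyde carbon is C8, without isomerising the alkene.

Step 9
Reactants: 5 1-({[(2E,6E)-3,7-dimethyl-8-(phenylsulfonyl)octa-2,6-dien-1-yl]oxy}methyl)-4-methoxybenzene, 10 (2E)-4-[(tert-butyldimethylsilyl)oxy]-3-methylbut-2-enal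
Product: 12 β-hydroxy sulfone (2E,6E,10E)-12-[(tert-butyldimethylsilyl)oxy]-1-[(4-methoxybenzyl)oxy]-3,7,11-trimethyl-8-(phenylsulfonyl)dodeca-2,6,10-trien-9-ol as a diastereomer mixture, via lithiated sulfone 11 (not isolated)
Conditions: n-BuLi, THF, −78 °C; then 10; AcOH, −78 °C
Reagents that add atoms: none
Why: The α-sulfonyl allyl carbanion adds through its α-carbon to the aldehyde (first stage of a Julia-type coupling), forming C8–C9; the two new centres form unselectively and are both erased in steps 10 and 11.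

Step 10
Reactants: 12 β-hydroxy sulfone
Product: 13 (2E,6E,10E)-12-[(tert-butyldimethylsilyl)oxy]-1-[(4-methoxybenzyl)oxy]-3,7,11-trimethyl-8-(phenylsulfonyl)dodeca-2,6,10-trien-9-one
Conditions: Dess–Martin periodinane, CH2Cl2, 0 °C → rt
Reagents that add atoms: none
Why: Dess–Martin oxidation of the secondary allylic alcohol gives the β-keto sulfone and removes the unselective C8 centre.

Step 11
Reactants: 13 β-keto sulfone
Product: 14 (2E,6E,10E)-12-[(tert-butyldimethylsilyl)oxy]-1-[(4-methoxybenzyl)oxy]-3,7,11-trimethyldodeca-2,6,10-trien-9-one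
Conditions: SmI2, THF/MeOH, −78 °C
Reagents that add atoms: none
Why: Reductive desulfonylation of a β-keto sulfone by electron transfer from SmI2 gives the samarium enolate, which methanol protonates at C9 at low temperature so that the skipped C1(10) alkene does not move into conjugation.

Step 12
Reactants: 14 enone
Product: 15 (2E,6E,9S,10E)-12-[(tert-butyldimethylsilyl)oxy]-1-[(4-methoxybenzyl)oxy]-3,7,11-trimethyldodeca-2,6,10-trien-9-ol
Conditions: (R)-1-methyl-3,3-diphenyltetrahydro-1H,3H-pyrrolo[1,2-c][1,3,2]oxazaborole [(R)-Me-CBS] (0.2 equiv), catecholborane, toluene, −78 °C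
Reagents that add atoms: none
Why: Corey–Bakshi–Shibata reduction in which the alkenyl arm acts as the large group and the CH2 arm as the small one, so that the (R)-catalyst should give the 8S allylic alcohol (germacrane C8), the β,β-disubstituted enone resisting conjugate reduction.

Step 13
Reactants: 15 (9S)-allylic alcohol
Product: 16 (2E,6E,9S,10E)-9,12-bis[(tert-butyldimethylsilyl)oxy]-3,7,11-trimethyldodeca-2,6,10-trien-1-yl 4-methoxybenzyl ether
Conditions: TBSCl, imidazole, DMF, rt
Reagents that add atoms: tert-butyldimethylsilyl chloride, CC(C)(C)[Si](C)(C)Cl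
Why: Imidazole-promoted silylation of the secondary allylic alcohol installs the C8 silyl ether that is carried through the key step.

Step 14
Reactants: 16 bis-silyl ether
Product: 17 (2E,4S,6E,10E)-4-[(tert-butyldimethylsilyl)oxy]-12-[(4-methoxybenzyl)oxy]-2,6,10-trimethyldodeca-2,6,10-trien-1-ol
Conditions: (+)-camphor-10-sulfonic acid (cat.), MeOH/CH2Cl2, −10 °C
Reagents that add atoms: none
Why: Acid-catalysed methanolysis cleaves the unhindered primary allylic silyl ether at C12 much faster than the hindered secondary one at C8, a standard selective desilylation.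

Step 15
Reactants: 17 C12 alcohol
Product: 18 (2E,6E,9S,10E)-9-[(tert-butyldimethylsilyl)oxy]-12-chloro-3,7,11-trimethyldodeca-2,6,10-trien-1-yl 4-methoxybenzyl ether
Conditions: PPh3, hexachloroacetone, CH2Cl2, −20 → 0 °C
Reagents that add atoms: hexachloroacetone, ClC(Cl)(Cl)C(=O)C(Cl)(Cl)Cl
Why: Appel-type chlorination under neutral conditions converts the primary allylic alcohol into the chloride without allylic transposition or loss of alkene geometry.

Step 16
Reactants: 18 allylic chloride
Product: 19 (2E,6E,9S,10E)-9-[(tert-butyldimethylsilyl)oxy]-12-chloro-3,7,11-trimethyldodeca-2,6,10-trien-1-ol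
Conditions: DDQ, CH2Cl2/pH 7 buffer, 0 °C
Reagents that add atoms: none
Why: Oxidative cleavage of the 4-methoxybenzyl ether by DDQ (hydride abstraction then hydrolysis) frees the C6 alcohol while the allylic chloride and the silyl ether are inert.

Step 17
Reactants: 19 hydroxy chloride
Product: 20 (3E,5S,7E,11E)-5-[(tert-butyldimethylsilyl)oxy]-3,7,11-trimethyl-1-oxacyclotrideca-3,7,11-triene (thirteen-membered C6–O–C12 ether, 8S)
Conditions: NaH, THF (0.005 M, slow addition), 60 °C
Reagents that add atoms: none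
Why: Intramolecular Williamson etherification under high dilution, in which the C6 alkoxide displaces the primary allylic chloride at C12 by SN2 and closes the thirteen-membered ring with all three E-alkenes intact.

Step 18
Reactants: 20 thirteen-membered diallylic ether
Product: 22 (1R,2E,6E,9S,10S)-9-[(tert-butyldimethylsilyl)oxy]-3,7-dimethyl-10-(prop-1-en-2-yl)cyclodeca-2,6-dien-1-ol [(6R,7S,8S)-8-silyloxygermacra-1(10)E,4E,11-trien-6-ol], via C6-lithio ether 21 (not isolated)
Conditions: n-BuLi, THF, −78 → −25 °C; AcOH, −78 °C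
Reagents that add atoms: none
Why: n-BuLi removes a C6 proton, which is allylic and α to oxygen, and the α-oxy allyllithium undergoes a concerted [2,3]-Wittig shift through a five-membered envelope that bonds C6 to C7 while O–C12 breaks and the C11=C12 isopropenyl alkene appears. The closest known reaction type is the [2,3]-Wittig ring contraction of thirteen-membered diallylic ethers to germacrane-type cyclodecadienols. The ten-membered ring is closed by this sigmatropic C6–C7 bond formation inside the macrocycle (a ring contraction through a fused five/ten-membered transition state), not by an ionic cyclisation. C7 is controlled by C8: allylic strain with the C13 methyl holds H8 in the plane of C7=C11 and the carbanion adds anti to the C8–O bond with C9 on the outside, which matches a crown-like ten-membered transition state in which the silyloxy group is equatorial. C6 follows from the E geometry of C7=C11 and the exo position of the C5 vinyl arm, which place H6 and H7 anti and the C6 oxygen trans to the C7 branch. The step needs lithiation at C6 and not at C12 and a single face of C7; the unsubstituted C5 beside C6, the cost of building a quaternary C4 from a C12 anion and the bulky silyloxy group on the (8S) centre should secure both, and a cold quench keeps the silyl group on O8.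

Step 19
Reactants: 22 isopropenyl alcohol
Product: 23 (1R,2E,6E,9S,10S)-9-[(tert-butyldimethylsilyl)oxy]-3,7-dimethyl-10-(propan-2-yl)cyclodeca-2,6-dien-1-ol
Conditions: H2 (1 atm), RhCl(PPh3)3 (cat.), toluene, rt
Reagents that add atoms: none
Why: Homogeneous hydrogenation with RhCl(PPh3)3 reduces the 1,1-disubstituted isopropenyl alkene far faster than the two trisubstituted ring alkenes and creates no stereocentre.

Step 20
Reactants: 23 dienol
Product: 24 (4R,5R,6S,7S,8S)-8-[(tert-butyldimethylsilyl)oxy]-4,5-epoxygermacr-1(10)E-en-6-ol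
Conditions: VO(acac)2 (cat.), t-BuOOH, CH2Cl2, 0 °C
Reagents that add atoms: tert-butyl hydroperoxide, CC(C)(C)OO
Why: Hydroxyl-directed epoxidation (Sharpless VO(acac)2/t-BuOOH) delivers oxygen from the vanadate ester of the C6 alcohol to C4=C5 only, and because allylic strain with the C15 methyl holds H6 in the alkene plane the oxygen arrives on the outer face syn to the C6 oxygen, setting C4 and C5 as 4R,5R.

Step 21
Reactants: 24 epoxy alcohol, 25 4-(allyloxy)benzoic acid
Product: 26 (4R,5R,6S,7S,8S)-8-[(tert-butyldimethylsilyl)oxy]-4,5-epoxygermacr-1(10)E-en-6-yl 4-(allyloxy)benzoate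
Conditions: DCC, 4-(dimethylamino)pyridine (cat.), CH2Cl2, rt
Reagents that add atoms: none
Why: Steglich esterification acylates the only free hydroxyl (C6) with retention, and the allyl ether keeps the phenol masked through the redox steps at C8.

Step 22
Reactants: 26 silyl ether ester
Product: 27 (4R,5R,6S,7R,8S)-4,5-epoxy-8-hydroxygermacr-1(10)E-en-6-yl 4-(allyloxy)benzoate
Conditions: Bu4NF, AcOH, THF, rt
Reagents that add atoms: none
Why: Fluoride-induced desilylation frees the C8 alcohol, the acetic acid buffer preventing migration of the ester from O6 to O8.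

Step 23
Reactants: 27 (8S)-alcohol
Product: 28 (4R,5R,6S,7S)-4,5-epoxy-8-oxogermacr-1(10)E-en-6-yl 4-(allyloxy)benzoate
Conditions: Pr4N[RuO4] (cat.), N-methylmorpholine N-oxide, 4 Å sieves, CH2Cl2, rt
Reagents that add atoms: none
Why: Ley–Griffith oxidation converts the secondary alcohol into the ketone under neutral conditions that spare the epoxide, the ring alkene and the allyl ether and should not enolise C7.

Step 24
Reactants: 28 C8 ketone
Product: 29 (4R,5R,6S,7R,8R)-4,5-epoxy-8-hydroxygermacr-1(10)E-en-6-yl 4-(allyloxy)benzoate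
Conditions: LiBH(s-Bu)3, THF, −78 °C; AcOH, −78 °C
Reagents that add atoms: none
Why: Reduction of an α-branched cyclic ketone by a bulky trialkylborohydride, where hydride should attack from the open peripheral side away from the C14 methyl and the ring interior, as with 2-alkylcyclohexanones, giving the alcohol cis to the isopropyl group and so setting C8 as 8R.

Step 25
Reactants: 29 allyl-protected ester
Product: 30 (4R,5R,6S,7R,8R)-4,5-epoxy-8-hydroxygermacr-1(10)E-en-6-yl 4-hydroxybenzoate (CNP0319712.1)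
Conditions: Pd(PPh3)4 (cat.), morpholine, THF, rt
Reagents that add atoms: none
Why: Tsuji–Trost deallylation, in which zerovalent palladium ionises the allyl aryl ether and morpholine traps the allyl fragment, frees the phenol without touching the epoxide, the ester or the ring alkene.

Compound list
1 | geraniol, (2E)-3,7-dimethylocta-2,6-dien-1-ol | CC(C)=CCC/C(C)=C/CO | starting material
2 | geranyl 4-methoxybenzyl ether, 1-({[(2E)-3,7-dimethylocta-2,6-dien-1-yl]oxy}methyl)-4-methoxybenzene | CC(C)=CCC/C(C)=C/COCc1ccc(OC)cc1 | intermediate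
3 | (2E,6E)-8-[(4-methoxybenzyl)oxy]-2,6-dimethylocta-2,6-dien-1-ol (C9 alcohol) | OC/C(C)=C/CC/C(C)=C/COCc1ccc(OC)cc1 | intermediate
4 | 1-({[(2E,6E)-8-bromo-3,7-dimethylocta-2,6-dien-1-yl]oxy}methyl)-4-methoxybenzene | BrC/C(C)=C/CC/C(C)=C/COCc1ccc(OC)cc1 | intermediate
5 | 1-({[(2E,6E)-3,7-dimethyl-8-(phenylsulfonyl)octa-2,6-dien-1-yl]oxy}methyl)-4-methoxybenzene (C9 sulfone) | O=S(=O)(C/C(C)=C/CC/C(C)=C/COCc1ccc(OC)cc1)c1ccccc1 | intermediate
6 | prenyl acetate, 3-methylbut-2-en-1-yl acetate | CC(C)=CCOC(C)=O | starting material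
7 | (2E)-4-hydroxy-3-methylbut-2-en-1-yl acetate | OC/C(C)=C/COC(C)=O | intermediate
8 | (2E)-4-[(tert-butyldimethylsilyl)oxy]-3-methylbut-2-en-1-yl acetate | CC(C)(C)[Si](C)(C)OC/C(C)=C/COC(C)=O | intermediate
9 | (2E)-4-[(tert-butyldimethylsilyl)oxy]-3-methylbut-2-en-1-ol | CC(C)(C)[Si](C)(C)OC/C(C)=C/CO | intermediate
10 | (2E)-4-[(tert-butyldimethylsilyl)oxy]-3-methylbut-2-enal (C8 enal) | CC(C)(C)[Si](C)(C)OC/C(C)=C/C=O | intermediate
11 | α-lithio derivative of sulfone 5, lithium on C9 | [Li]C(/C(C)=C/CC/C(C)=C/COCc1ccc(OC)cc1)S(=O)(=O)c1ccccc1 | intermediate (not isolated)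
12 | (2E,6E,10E)-12-[(tert-butyldimethylsilyl)oxy]-1-[(4-methoxybenzyl)oxy]-3,7,11-trimethyl-8-(phenylsulfonyl)dodeca-2,6,10-trien-9-ol, mixture of diastereomers at the carbinol and sulfonyl carbons | CC(C)(C)[Si](C)(C)OC/C(C)=C/C(O)C(/C(C)=C/CC/C(C)=C/COCc1ccc(OC)cc1)S(=O)(=O)c1ccccc1 | intermediate
13 | (2E,6E,10E)-12-[(tert-butyldimethylsilyl)oxy]-1-[(4-methoxybenzyl)oxy]-3,7,11-trimethyl-8-(phenylsulfonyl)dodeca-2,6,10-trien-9-one | CC(C)(C)[Si](C)(C)OC/C(C)=C/C(=O)C(/C(C)=C/CC/C(C)=C/COCc1ccc(OC)cc1)S(=O)(=O)c1ccccc1 | intermediate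
14 | (2E,6E,10E)-12-[(tert-butyldimethylsilyl)oxy]-1-[(4-methoxybenzyl)oxy]-3,7,11-trimethyldodeca-2,6,10-trien-9-one | CC(C)(C)[Si](C)(C)OC/C(C)=C/C(=O)C/C(C)=C/CC/C(C)=C/COCc1ccc(OC)cc1 | intermediate
15 | (2E,6E,9S,10E)-12-[(tert-butyldimethylsilyl)oxy]-1-[(4-methoxybenzyl)oxy]-3,7,11-trimethyldodeca-2,6,10-trien-9-ol (8S in germacrane numbering) | CC(C)(C)[Si](C)(C)OC/C(C)=C/[C@@H](O)C/C(C)=C/CC/C(C)=C/COCc1ccc(OC)cc1 | intermediate
16 | (2E,6E,9S,10E)-9,12-bis[(tert-butyldimethylsilyl)oxy]-3,7,11-trimethyldodeca-2,6,10-trien-1-yl 4-methoxybenzyl ether | CC(C)(C)[Si](C)(C)OC/C(C)=C/[C@@H](O[Si](C)(C)C(C)(C)C)C/C(C)=C/CC/C(C)=C/COCc1ccc(OC)cc1 | intermediate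
17 | (2E,4S,6E,10E)-4-[(tert-butyldimethylsilyl)oxy]-12-[(4-methoxybenzyl)oxy]-2,6,10-trimethyldodeca-2,6,10-trien-1-ol (free C12 alcohol) | OC/C(C)=C/[C@@H](O[Si](C)(C)C(C)(C)C)C/C(C)=C/CC/C(C)=C/COCc1ccc(OC)cc1 | intermediate
18 | (2E,6E,9S,10E)-9-[(tert-butyldimethylsilyl)oxy]-12-chloro-3,7,11-trimethyldodeca-2,6,10-trien-1-yl 4-methoxybenzyl ether | ClC/C(C)=C/[C@@H](O[Si](C)(C)C(C)(C)C)C/C(C)=C/CC/C(C)=C/COCc1ccc(OC)cc1 | intermediate
19 | (2E,6E,9S,10E)-9-[(tert-butyldimethylsilyl)oxy]-12-chloro-3,7,11-trimethyldodeca-2,6,10-trien-1-ol | ClC/C(C)=C/[C@@H](O[Si](C)(C)C(C)(C)C)C/C(C)=C/CC/C(C)=C/CO | intermediate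
20 | (3E,5S,7E,11E)-5-[(tert-butyldimethylsilyl)oxy]-3,7,11-trimethyl-1-oxacyclotrideca-3,7,11-triene (C6–O–C12 ether, 8S) | C/C1=C\CC/C(C)=C/COC/C(C)=C/[C@@H](O[Si](C)(C)C(C)(C)C)C1 | intermediate
21 | C6-lithio derivative of ether 20 | C/C1=C\CC/C(C)=C/C([Li])OC/C(C)=C/[C@@H](O[Si](C)(C)C(C)(C)C)C1 | intermediate (not isolated)
22 | (1R,2E,6E,9S,10S)-9-[(tert-butyldimethylsilyl)oxy]-3,7-dimethyl-10-(prop-1-en-2-yl)cyclodeca-2,6-dien-1-ol, (6R,7S,8S)-8-silyloxygermacra-1(10)E,4E,11-trien-6-ol | C/C1=C\CC/C(C)=C/[C@@H](O)[C@H](C(C)=C)[C@@H](O[Si](C)(C)C(C)(C)C)C1 | intermediate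
23 | (1R,2E,6E,9S,10S)-9-[(tert-butyldimethylsilyl)oxy]-3,7-dimethyl-10-(propan-2-yl)cyclodeca-2,6-dien-1-ol | C/C1=C\CC/C(C)=C/[C@@H](O)[C@H](C(C)C)[C@@H](O[Si](C)(C)C(C)(C)C)C1 | intermediate
24 | (4R,5R,6S,7S,8S)-8-[(tert-butyldimethylsilyl)oxy]-4,5-epoxygermacr-1(10)E-en-6-ol | C/C1=C\CC[C@@]2(C)O[C@@H]2[C@@H](O)[C@H](C(C)C)[C@@H](O[Si](C)(C)C(C)(C)C)C1 | intermediate
25 | 4-(allyloxy)benzoic acid, 4-(prop-2-en-1-yloxy)benzoic acid | C=CCOc1ccc(C(=O)O)cc1 | starting material
26 | (4R,5R,6S,7S,8S)-8-[(tert-butyldimethylsilyl)oxy]-4,5-epoxygermacr-1(10)E-en-6-yl 4-(allyloxy)benzoate | C/C1=C\CC[C@@]2(C)O[C@@H]2[C@@H](OC(=O)c2ccc(OCC=C)cc2)[C@H](C(C)C)[C@@H](O[Si](C)(C)C(C)(C)C)C1 | intermediate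
27 | (4R,5R,6S,7R,8S)-4,5-epoxy-8-hydroxygermacr-1(10)E-en-6-yl 4-(allyloxy)benzoate | C/C1=C\CC[C@@]2(C)O[C@@H]2[C@@H](OC(=O)c2ccc(OCC=C)cc2)[C@H](C(C)C)[C@@H](O)C1 | intermediate
28 | (4R,5R,6S,7S)-4,5-epoxy-8-oxogermacr-1(10)E-en-6-yl 4-(allyloxy)benzoate | C/C1=C\CC[C@@]2(C)O[C@@H]2[C@@H](OC(=O)c2ccc(OCC=C)cc2)[C@H](C(C)C)C(=O)C1 | intermediate
29 | (4R,5R,6S,7R,8R)-4,5-epoxy-8-hydroxygermacr-1(10)E-en-6-yl 4-(allyloxy)benzoate | C/C1=C\CC[C@@]2(C)O[C@@H]2[C@@H](OC(=O)c2ccc(OCC=C)cc2)[C@H](C(C)C)[C@H](O)C1 | intermediate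
30 | (4R,5R,6S,7R,8R)-4,5-epoxy-8-hydroxygermacr-1(10)E-en-6-yl 4-hydroxybenzoate, CNP0319712.1 | C/C1=C\CC[C@@]2(C)O[C@@H]2[C@@H](OC(=O)c2ccc(O)cc2)[C@H](C(C)C)[C@H](O)C1 | target

Total step count: 25. Longest linear sequence: 21 steps (steps 1–4 and 9–25, from geraniol).

Steps most likely to fail

Step 18. Lithiation may also occur at C12, the C6 anion may undergo a [1,2]-shift, or it may add to the other face of C7=C11, so that regio- or stereoisomeric alcohols form instead of one product. The fallback makes the same C6–C7 bond by a Barbier-type macrocyclisation and sets out from hydroxy chloride 19. MnO2 in CH2Cl2 should oxidise the C6 allylic alcohol to the chloro enal F1. Slow addition of the chloro enal F1 to CrCl2 in THF at high dilution should form the allylchromium reagent at C12, which adds through C7 to the C6 aldehyde in a chair-like six-membered transition state (Nozaki–Hiyama allylation) with the anti arrangement. This comes back to the route at alcohol 22.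

Step 24. Hydride delivery may show poor facial selectivity, or the β-acyloxy ketone may lose its benzoate by elimination before it is reduced. The fallback inverts C8 by substitution and sets out from the 8S alcohol 27, leaving out steps 23 and 24. A Mitsunobu reaction with 4-nitrobenzoic acid, PPh3 and diisopropyl azodicarboxylate in toluene should give the inverted C8 4-nitrobenzoate F2 by SN2 displacement. K2CO3 in MeOH at 0 °C should then remove the activated nitrobenzoate from the diester F2 while the hindered, electron-rich C6 ester stays. This comes back to the route at alcohol 29.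

Step 17. Intermolecular etherification may outpace ring closure and give oligomers. The fallback closes the ring through a π-allyl complex and sets out from alcohol 17. Methyl chloroformate and pyridine should give the allylic methyl carbonate F3, and DDQ should then free the C6 alcohol to give the hydroxy carbonate F4. Pd(PPh3)4 in THF under dilution should ionise the hydroxy carbonate F4 with loss of CO2, and the alkoxide generated by the expelled methoxide should attack the less hindered C12 terminus of the π-allyl unit (Tsuji–Trost allylic etherification). This comes back to the route at ether 20.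

Further compounds
F1 | step 18 | (2E,6E,9S,10E)-9-[(tert-butyldimethylsilyl)oxy]-12-chloro-3,7,11-trimethyldodeca-2,6,10-trienal (chloro enal) | ClC/C(C)=C/[C@@H](O[Si](C)(C)C(C)(C)C)C/C(C)=C/CC/C(C)=C/C=O
F2 | step 24 | 4-nitrobenzoate of alcohol 29 at the C8 oxygen, C8 configuration as in 29 | C/C1=C\CC[C@@]2(C)O[C@@H]2[C@@H](OC(=O)c2ccc(OCC=C)cc2)[C@H](C(C)C)[C@H](OC(=O)c2ccc([N+](=O)[O-])cc2)C1
F3 | step 17 | (2E,4S,6E,10E)-4-[(tert-butyldimethylsilyl)oxy]-12-[(4-methoxybenzyl)oxy]-2,6,10-trimethyldodeca-2,6,10-trien-1-yl methyl carbonate | COC(=O)OC/C(C)=C/[C@@H](O[Si](C)(C)C(C)(C)C)C/C(C)=C/CC/C(C)=C/COCc1ccc(OC)cc1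
F4 | step 17 | (2E,4S,6E,10E)-4-[(tert-butyldimethylsilyl)oxy]-12-hydroxy-2,6,10-trimethyldodeca-2,6,10-trien-1-yl methyl carbonate | COC(=O)OC/C(C)=C/[C@@H](O[Si](C)(C)C(C)(C)C)C/C(C)=C/CC/C(C)=C/CO
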